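**Retrosynthetic overview**

1. Target 14 ⇐ hydrogenolysis of the perbenzylated gallate 13 ⇐ phenol-selective 7-O-galloylation of diol 11 with acid chloride 12; the 3-OH comes from Baeyer–Villiger oxidation (retention) of the 2,3-trans 3-acetylflavan 9.
2. Ring C is the only ring made (rings A, B and the galloyl ring are bought): 9 ⇐ achiral enone 6 by a catalytic asymmetric hydride shift/cyclization that moves one H from C2 to C4 and then joins C2 to C3.
3. Enabling feature: in 6 the O1–CH2 group carrying ring B (C–H made hydridic by O1 and by the para-oxygen of ring B) lies 1,5 to C4, the enone β-carbon on ring A, and C4 is CH2 in the target. Both ortho oxygens of ring A carry the same benzyl group, so the two donor sites are equivalent and the spare one protects O5.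
4. 6 ⇐ Wittig olefination of aldehyde 4 ⇐ double O-alkylation of 2 with benzyl chloride 3 ⇐ para-selective pivaloylation of 2,4,6-trihydroxybenzaldehyde 1; the O7 pivalate tempers ring A as a donor and is later shed together with the acetate.

Key step: step 4

Remark: step 4 is written for the enantiomer of the amine/phosphate pair that gives the (2S,3S)-ketone. TRIP = 3,3'-bis(2,4,6-triisopropylphenyl)-1,1'-binaphthyl-2,2'-diyl hydrogen phosphate.

**Step 1**
Reactants: 1 2,4,6-trihydroxybenzaldehyde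
Product: 2 4-formyl-3,5-dihydroxyphenyl pivalate
Conditions: PivCl (1.0 equiv), Et3N (1.1 equiv), THF, −20 to 0 °C
Reagents that add atoms: pivaloyl chloride, CC(C)(C)C(=O)Cl
Why: Selective O-acylation of the most acidic, non-chelated para hydroxyl should occur because both ortho hydroxyls are tied up in hydrogen bonds to the formyl oxygen.

**Step 2**
Reactants: 2 4-formyl-3,5-dihydroxyphenyl pivalate; 3 3,4-bis(benzyloxy)benzyl chloride (2.3 equiv)
Product: 4 3,5-bis{[3,4-bis(benzyloxy)benzyl]oxy}-4-formylphenyl pivalate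
Conditions: K2CO3, KI (cat.), DMF, 45 °C
Reagents that add atoms: 3,4-bis(benzyloxy)benzyl chloride (3), ClCc1ccc(OCc2ccccc2)c(OCc2ccccc2)c1
Why: Iodide-assisted Williamson ether synthesis on both ortho phenols should proceed while the hindered pivalate survives anhydrous carbonate.

**Step 3**
Reactants: 4 3,5-bis{[3,4-bis(benzyloxy)benzyl]oxy}-4-formylphenyl pivalate; 5 1-(triphenylphosphoranylidene)propan-2-one
Product: 6 3,5-bis{[3,4-bis(benzyloxy)benzyl]oxy}-4-[(1E)-3-oxobut-1-en-1-yl]phenyl pivalate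
Conditions: toluene, 110 °C
Reagents that add atoms: 1-(triphenylphosphoranylidene)propan-2-one (5), CC(=O)C=P(c1ccccc1)(c1ccccc1)c1ccccc1
Why: Wittig olefination with a stabilised ylide should give the (E)-enone under neutral conditions that spare the aryl pivalate.

**Step 4**
Reactants: 6 3,5-bis{[3,4-bis(benzyloxy)benzyl]oxy}-4-[(1E)-3-oxobut-1-en-1-yl]phenyl pivalate
Product: 9 (2S,3S)-3-acetyl-2-[3,4-bis(benzyloxy)phenyl]-5-{[3,4-bis(benzyloxy)benzyl]oxy}-3,4-dihydro-2H-chromen-7-yl pivalate, via iminium ion 7 (not isolated), via oxocarbenium enamine 8 (not isolated)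
Conditions: valine tert-butyl ester·TRIP salt (20 mol %, the enantiopure matched pair giving (2S,3S)-9), toluene, 60 °C
Reagents that add atoms: none
Why: Proposed new method: the ammonium salt condenses with enone 6 to iminium ion 7, whose β-carbon C4 takes a hydride from the benzylic CH2 of an ortho ether in a suprafacial 1,5-shift through a six-membered transition state, and the enamine carbon C3 of the resulting oxocarbenium enamine 8 then attacks the oxocarbenium carbon C2 before hydrolysis releases ketone 9 and the catalyst. The closest known reaction types are the Sc(OTf)3-catalysed hydride shift/cyclization of ortho-benzyloxy benzylidene malonates to 2-arylchromans, the amine-catalysed enantioselective hydride shift/cyclization of ortho-dialkylamino cinnamaldehydes, and the transfer hydrogenation of enones by amino ester phosphate salts, which shows hydride delivery to this kind of iminium ion. Ring C closes in a 6-(enolexo)-endo-trig mode. C2 is set by catalyst control in the C–C bond formation, the (E)-oxocarbenium ion holding ring B pseudo-equatorial in a chair-like transition state while the valine-derived enamine and the ion-paired chiral phosphate shield one of its faces; C3 is set by thermodynamic control, the epimerisable α-carbon settling in the 2,3-trans diequatorial form. The step needs selectivity between the two ortho benzylic donors and for hydride shift over hydrolysis or ionisation of the ethers: ring A carries the same benzyl group on both ortho oxygens, so either donor gives 9, the para-oxygen of ring B makes the C2–H bond hydridic, and the weakly acidic salt should leave the ethers intact.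

**Step 5**
Reactants: 9 (2S,3S)-3-acetyl-2-[3,4-bis(benzyloxy)phenyl]-5-{[3,4-bis(benzyloxy)benzyl]oxy}-3,4-dihydro-2H-chromen-7-yl pivalate
Product: 10 (2R,3S)-3-acetoxy-2-[3,4-bis(benzyloxy)phenyl]-5-{[3,4-bis(benzyloxy)benzyl]oxy}-3,4-dihydro-2H-chromen-7-yl pivalate
Conditions: mCPBA, CH2Cl2, 0 °C to rt
Reagents that add atoms: mCPBA (3-chloroperbenzoic acid), O=C(OO)c1cccc(Cl)c1
Why: In this Baeyer–Villiger oxidation the secondary carbon C3 should migrate in preference to methyl and with retention, so the 2,3-trans relationship passes into the acetate and the carbonyl that could open ring C by β-elimination is removed.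

**Step 6**
Reactants: 10 (2R,3S)-3-acetoxy-2-[3,4-bis(benzyloxy)phenyl]-5-{[3,4-bis(benzyloxy)benzyl]oxy}-3,4-dihydro-2H-chromen-7-yl pivalate
Product: 11 (2R,3S)-2-[3,4-bis(benzyloxy)phenyl]-5-{[3,4-bis(benzyloxy)benzyl]oxy}-3,4-dihydro-2H-chromene-3,7-diol
Conditions: K2CO3 (cat.), MeOH/THF, rt to 40 °C
Reagents that add atoms: none
Why: Carbonate-catalysed transesterification with methanol should cleave the alkyl acetate and the aryl pivalate together, and no stereocentre is epimerisable once C3 carries no carbonyl.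

**Step 7**
Reactants: 11 (2R,3S)-2-[3,4-bis(benzyloxy)phenyl]-5-{[3,4-bis(benzyloxy)benzyl]oxy}-3,4-dihydro-2H-chromene-3,7-diol; 12 3,4,5-tris(benzyloxy)benzoyl chloride (1.05 equiv)
Product: 13 (2R,3S)-2-[3,4-bis(benzyloxy)phenyl]-5-{[3,4-bis(benzyloxy)benzyl]oxy}-3-hydroxy-3,4-dihydro-2H-chromen-7-yl 3,4,5-tris(benzyloxy)benzoate
Conditions: Et3N (1.2 equiv), CH2Cl2, −20 to 0 °C, no acyl-transfer catalyst
Reagents that add atoms: 3,4,5-tris(benzyloxy)benzoyl chloride (12), O=C(Cl)c1cc(OCc2ccccc2)c(OCc2ccccc2)c(OCc2ccccc2)c1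
Why: Chemoselective acylation of the phenoxide over the hindered neutral secondary alcohol, which should not react with an aroyl chloride at low temperature without a nucleophilic catalyst.

**Step 8**
Reactants: 13 (2R,3S)-2-[3,4-bis(benzyloxy)phenyl]-5-{[3,4-bis(benzyloxy)benzyl]oxy}-3-hydroxy-3,4-dihydro-2H-chromen-7-yl 3,4,5-tris(benzyloxy)benzoate
Product: 14 (2R,3S)-2-(3,4-dihydroxyphenyl)-3,5-dihydroxy-3,4-dihydro-2H-chromen-7-yl 3,4,5-trihydroxybenzoate
Conditions: H2 (1 atm), Pd(OH)2/C, THF/MeOH, rt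
Reagents that add atoms: none
Why: Catalytic hydrogenolysis should remove the seven benzyl ethers and the oxygenated benzyl group on O5 under neutral conditions that leave the aryl ester and the cyclic C2–O1 bond untouched.

**Compound list**

1 | 2,4,6-trihydroxybenzaldehyde | O=Cc1c(O)cc(O)cc1O | starting material
2 | 4-formyl-3,5-dihydroxyphenyl pivalate | CC(C)(C)C(=O)Oc1cc(O)c(C=O)c(O)c1 | intermediate
3 | 3,4-bis(benzyloxy)benzyl chloride | ClCc1ccc(OCc2ccccc2)c(OCc2ccccc2)c1 | starting material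
4 | 3,5-bis{[3,4-bis(benzyloxy)benzyl]oxy}-4-formylphenyl pivalate | CC(C)(C)C(=O)Oc1cc(OCc2ccc(OCc3ccccc3)c(OCc3ccccc3)c2)c(C=O)c(OCc2ccc(OCc3ccccc3)c(OCc3ccccc3)c2)c1 | intermediate
5 | 1-(triphenylphosphoranylidene)propan-2-one | CC(=O)C=P(c1ccccc1)(c1ccccc1)c1ccccc1 | starting material
6 | 3,5-bis{[3,4-bis(benzyloxy)benzyl]oxy}-4-[(1E)-3-oxobut-1-en-1-yl]phenyl pivalate | CC(=O)/C=C/c1c(OCc2ccc(OCc3ccccc3)c(OCc3ccccc3)c2)cc(OC(=O)C(C)(C)C)cc1OCc1ccc(OCc2ccccc2)c(OCc2ccccc2)c1 | intermediate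
7 | iminium ion of enone 6 with valine tert-butyl ester (cation; counter-ion TRIP phosphate; valine stereochemistry not shown here or in 8) | CC(=[NH+]C(C(C)C)C(=O)OC(C)(C)C)/C=C/c1c(OCc2ccc(OCc3ccccc3)c(OCc3ccccc3)c2)cc(OC(=O)C(C)(C)C)cc1OCc1ccc(OCc2ccccc2)c(OCc2ccccc2)c1 | intermediate
8 | ring-open oxocarbenium enamine after the 1,5-hydride shift: ring A bears O+=CH–(ring B) and CH2–CH=C(CH3)–NH–(valine tert-butyl ester) (cation; counter-ion TRIP phosphate) | CC(NC(C(C)C)C(=O)OC(C)(C)C)=CCc1c(OCc2ccc(OCc3ccccc3)c(OCc3ccccc3)c2)cc(OC(=O)C(C)(C)C)cc1[O+]=Cc1ccc(OCc2ccccc2)c(OCc2ccccc2)c1 | intermediate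
9 | (2S,3S)-3-acetyl-2-[3,4-bis(benzyloxy)phenyl]-5-{[3,4-bis(benzyloxy)benzyl]oxy}-3,4-dihydro-2H-chromen-7-yl pivalate (2,3-trans; same spatial arrangement at C2 as the target, the descriptor differs only through the priority rules) | CC(C)(C)C(=O)Oc1cc(OCc2ccc(OCc3ccccc3)c(OCc3ccccc3)c2)c2c(c1)O[C@H](c1ccc(OCc3ccccc3)c(OCc3ccccc3)c1)[C@@H](C(C)=O)C2 | intermediate
10 | (2R,3S)-3-acetoxy-2-[3,4-bis(benzyloxy)phenyl]-5-{[3,4-bis(benzyloxy)benzyl]oxy}-3,4-dihydro-2H-chromen-7-yl pivalate | CC(C)(C)C(=O)Oc1cc(OCc2ccc(OCc3ccccc3)c(OCc3ccccc3)c2)c2c(c1)O[C@H](c1ccc(OCc3ccccc3)c(OCc3ccccc3)c1)[C@@H](OC(C)=O)C2 | intermediate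
11 | (2R,3S)-2-[3,4-bis(benzyloxy)phenyl]-5-{[3,4-bis(benzyloxy)benzyl]oxy}-3,4-dihydro-2H-chromene-3,7-diol | Oc1cc(OCc2ccc(OCc3ccccc3)c(OCc3ccccc3)c2)c2c(c1)O[C@H](c1ccc(OCc3ccccc3)c(OCc3ccccc3)c1)[C@@H](O)C2 | intermediate
12 | 3,4,5-tris(benzyloxy)benzoyl chloride | O=C(Cl)c1cc(OCc2ccccc2)c(OCc2ccccc2)c(OCc2ccccc2)c1 | starting material
13 | (2R,3S)-2-[3,4-bis(benzyloxy)phenyl]-5-{[3,4-bis(benzyloxy)benzyl]oxy}-3-hydroxy-3,4-dihydro-2H-chromen-7-yl 3,4,5-tris(benzyloxy)benzoate | O=C(Oc1cc(OCc2ccc(OCc3ccccc3)c(OCc3ccccc3)c2)c2c(c1)O[C@H](c1ccc(OCc3ccccc3)c(OCc3ccccc3)c1)[C@@H](O)C2)c1cc(OCc2ccccc2)c(OCc2ccccc2)c(OCc2ccccc2)c1 | intermediate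
14 | (2R,3S)-2-(3,4-dihydroxyphenyl)-3,5-dihydroxy-3,4-dihydro-2H-chromen-7-yl 3,4,5-trihydroxybenzoate | O=C(Oc1cc(O)c2c(c1)O[C@H](c1ccc(O)c(O)c1)[C@@H](O)C2)c1cc(O)c(O)c(O)c1 | target

**Step count and risks**

Total step count: 8. Longest linear sequence: 8 steps (1 to 14).

Steps most likely to fail:

1. Step 4 (proposed new method). The ketiminium ion may be too weak a hydride acceptor next to the electron-rich ring A. Water may intercept the oxocarbenium ion, with loss of the benzyl group as its aldehyde. The C2 configuration may erode through amine-mediated opening and re-closure of ring C. Fallback: setting out from aldehyde 4, Knoevenagel condensation with allyl acetoacetate (piperidinium acetate cat., toluene, molecular sieves) would give the doubly activated alkylidene acetoacetate F1. Sc(OTf)3 (cat., 1,2-dichloroethane, 40–60 °C) should then effect the known Lewis-acid hydride shift/cyclization of this substrate class to the racemic chroman keto ester F2. Pd(PPh3)4 with morpholine (THF, rt to 40 °C) would remove the allyl ester with decarboxylation, the α-carbon settling trans, to give the racemic ketone, that is 9 together with its enantiomer, the (2R,3R)-ketone F3. Preparative chromatography on a chiral stationary phase would remove F3 and return to the route at 9.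

2. Step 5. Oxygen insertion at the hindered ketone may be slow, allowing the peracid to oxidise the electron-rich rings instead. Fallback: setting out from ketone 9, methylenation with the Tebbe reagent Cp2Ti(μ-Cl)(μ-CH2)AlMe2 (THF, −40 to 0 °C, where the pivalate should be spared) would give the isopropenyl flavan F4. Ozonolysis in CH2Cl2/MeOH at −78 °C would give the methoxy hydroperoxide F5. Ac2O/Et3N/DMAP would then trigger its Criegee rearrangement, C3 migrating to oxygen with retention, returning to the route at acetate 10.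

3. Step 7. Acylation of the secondary hydroxyl may compete with phenol acylation, giving over-acylated material. Fallback: setting out from diol 11, TBSOTf/2,6-lutidine would silylate both hydroxyls to the bis-silyl ether F6. KHF2 in MeOH would cleave only the aryl silyl ether to the 3-O-silyl phenol F7. Acylation with 12 (Et3N, DMAP, CH2Cl2) would give the silylated gallate F8, and HF·pyridine in THF would free the 3-hydroxyl and return to the route at 13.

**Further compounds**

F1 | step 4 | allyl 2-acetyl-3-[2,6-bis{[3,4-bis(benzyloxy)benzyl]oxy}-4-(pivaloyloxy)phenyl]prop-2-enoate (E/Z mixture) | C=CCOC(=O)C(C(C)=O)=Cc1c(OCc2ccc(OCc3ccccc3)c(OCc3ccccc3)c2)cc(OC(=O)C(C)(C)C)cc1OCc1ccc(OCc2ccccc2)c(OCc2ccccc2)c1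
F2 | step 4 | allyl 3-acetyl-2-[3,4-bis(benzyloxy)phenyl]-5-{[3,4-bis(benzyloxy)benzyl]oxy}-7-(pivaloyloxy)-3,4-dihydro-2H-chromene-3-carboxylate (racemic mixture of diastereomers, no configuration assigned) | C=CCOC(=O)C1(C(C)=O)Cc2c(OCc3ccc(OCc4ccccc4)c(OCc4ccccc4)c3)cc(OC(=O)C(C)(C)C)cc2OC1c1ccc(OCc2ccccc2)c(OCc2ccccc2)c1
F3 | step 4 | (2R,3R)-3-acetyl-2-[3,4-bis(benzyloxy)phenyl]-5-{[3,4-bis(benzyloxy)benzyl]oxy}-3,4-dihydro-2H-chromen-7-yl pivalate (enantiomer of 9) | CC(C)(C)C(=O)Oc1cc(OCc2ccc(OCc3ccccc3)c(OCc3ccccc3)c2)c2c(c1)O[C@@H](c1ccc(OCc3ccccc3)c(OCc3ccccc3)c1)[C@H](C(C)=O)C2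
F4 | step 5 | (2S,3R)-2-[3,4-bis(benzyloxy)phenyl]-5-{[3,4-bis(benzyloxy)benzyl]oxy}-3-(prop-1-en-2-yl)-3,4-dihydro-2H-chromen-7-yl pivalate (2,3-trans) | CC(C)(C)C(=O)Oc1cc(OCc2ccc(OCc3ccccc3)c(OCc3ccccc3)c2)c2c(c1)O[C@H](c1ccc(OCc3ccccc3)c(OCc3ccccc3)c1)[C@@H](C(C)=C)C2
F5 | step 5 | (2S,3S)-2-[3,4-bis(benzyloxy)phenyl]-5-{[3,4-bis(benzyloxy)benzyl]oxy}-3-(1-hydroperoxy-1-methoxyethyl)-3,4-dihydro-2H-chromen-7-yl pivalate (both configurations at the hydroperoxy carbon) | CC(C)(C)C(=O)Oc1cc(OCc2ccc(OCc3ccccc3)c(OCc3ccccc3)c2)c2c(c1)O[C@H](c1ccc(OCc3ccccc3)c(OCc3ccccc3)c1)[C@@H](C(C)(OC)OO)C2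
F6 | step 7 | (2R,3S)-2-[3,4-bis(benzyloxy)phenyl]-5-{[3,4-bis(benzyloxy)benzyl]oxy}-3,7-bis(tert-butyldimethylsilyloxy)-3,4-dihydro-2H-chromene | CC(C)(C)[Si](C)(C)Oc1cc(OCc2ccc(OCc3ccccc3)c(OCc3ccccc3)c2)c2c(c1)O[C@H](c1ccc(OCc3ccccc3)c(OCc3ccccc3)c1)[C@@H](O[Si](C)(C)C(C)(C)C)C2
F7 | step 7 | (2R,3S)-2-[3,4-bis(benzyloxy)phenyl]-5-{[3,4-bis(benzyloxy)benzyl]oxy}-3-(tert-butyldimethylsilyloxy)-3,4-dihydro-2H-chromen-7-ol | Oc1cc(OCc2ccc(OCc3ccccc3)c(OCc3ccccc3)c2)c2c(c1)O[C@H](c1ccc(OCc3ccccc3)c(OCc3ccccc3)c1)[C@@H](O[Si](C)(C)C(C)(C)C)C2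
F8 | step 7 | (2R,3S)-2-[3,4-bis(benzyloxy)phenyl]-5-{[3,4-bis(benzyloxy)benzyl]oxy}-3-(tert-butyldimethylsilyloxy)-3,4-dihydro-2H-chromen-7-yl 3,4,5-tris(benzyloxy)benzoate | O=C(Oc1cc(OCc2ccc(OCc3ccccc3)c(OCc3ccccc3)c2)c2c(c1)O[C@H](c1ccc(OCc3ccccc3)c(OCc3ccccc3)c1)[C@@H](O[Si](C)(C)C(C)(C)C)C2)c1cc(OCc2ccccc2)c(OCc2ccccc2)c(OCc2ccccc2)c1
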